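## Retrosynthetic overview
- The target is a catechin unit whose 3'-O is joined to C-3''' of an afzelechin unit. Disconnect the Ar–O–Ar bond into a 3'-OH phenol (catechin-type, **6**) and a 3'''-aryl triflate (afzelechin-type, **8**).
- Both halves come from the same intermediate **6**, made from (+)-catechin (2R,3S), which supplies all four stereocentres. They are never touched.
- The B-ring catechol is desymmetrised by protecting it as a diphenylmethylene ketal, benzylating the A-ring and 3-OH groups, and opening the ketal regioselectively.
- Ring-formation order: the two chromane rings are already present in catechin, so the only new ring-linking bond is the diaryl ether, formed by a photochemical Ni-catalysed C–O coupling. A final global hydrogenolysis gives the target.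

Assumptions:
- Both flavan units are (2R,3S), 2,3-trans, i.e. (+)-catechin and (+)-afzelechin configuration. I confirmed this from the target SMILES.
- Lewis-acid ionisation of the ketal cleaves the C–O(3') bond preferentially, because the 3'-aryloxide is the better leaving group and the 4'-oxygen better stabilises the oxocarbenium. The 3'-OH/4'-OCHPh2 isomer is taken as major and separated chromatographically.

## Route

**Step 1**
Reactants: 1 (+)-catechin; 2 dichlorodiphenylmethane
Product: 3 (+)-catechin 3',4'-O-diphenylmethylene ketal
Conditions: Ph2CCl2 (1.2 equiv), K2CO3 (2.5 equiv), MeCN, 60 °C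
Reagents that add atoms: Ph2CCl2, ClC(Cl)(c1ccccc1)c1ccccc1 (leaves a CPh2 bridge)
Why: Catechol O-alkylation followed by intramolecular capture of the oxocarbenium gives the cyclic diaryl ketal. This masks the B-ring catechol and blocks quinone-methide-mediated C-2 epimerisation in the next step. C-2 and C-3 are untouched.

**Step 2**
Reactants: 3; 4 benzyl bromide
Product: 5 3,5,7-tri-O-benzyl-3',4'-O-diphenylmethylene-(+)-catechin
Conditions: NaH (4 equiv), BnBr (3.6 equiv), TBAI (cat.), DMF, 0 °C to rt
Reagents that add atoms: BnBr, BrCc1ccccc1
Why: Williamson etherification of the three remaining OH groups. The B-ring oxygens are blocked, so no retro-oxa-Michael ring opening can occur and both stereocentres are retained.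

**Step 3**
Reactants: 5
Product: 6 3,5,7-tri-O-benzyl-4'-O-benzhydryl-(+)-catechin, with free 3'-OH
Conditions: Et3SiH (4 equiv), BF3·OEt2 (3 equiv), CH2Cl2, –40 to 0 °C; separate the regioisomer by chromatography
Reagents that add atoms: none (Et3SiH adds only H)
Why: This is a Lewis-acid-promoted reductive ring opening of an acetal (ionisation, then hydride capture). It delivers the hydride to the 4'-O-stabilised oxocarbenium and leaves the more acidic 3'-O as the free phenol. C-2 and C-3 are not involved.

**Step 4**
Reactants: 6; 7 triflic anhydride (half of the batch of 6)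
Product: 8 3'-O-triflate of 6
Conditions: Tf2O (1.3 equiv), pyridine, CH2Cl2, 0 °C
Reagents that add atoms: Tf2O, O=S(=O)(C(F)(F)F)OS(=O)(=O)C(F)(F)F (leaves a SO2CF3 group)
Why: Standard sulfonylation of the free phenol. This makes C-3' an aryl electrophile ortho to the 4'-OCHPh2 group, which is the afzelechin-type partner after coupling.

**Step 5**
Reactants: 6 (phenol, 1.0 equiv); 8 (aryl triflate, 1.5 equiv)
Product: 9 fully protected dimer (3'-O-3''' diaryl ether)
Conditions: NiBr2·glyme (10 mol%), dtbbpy (10 mol%), 4CzIPN (2 mol%), K3PO4 (2 equiv), DMA, 455 nm LEDs, 30 °C, 24 h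
Reagents that add atoms: none
Why: Proposed new method: a Ni/photoredox Ullmann-type C–O coupling of an aryl triflate with a phenol, here a doubly ortho-alkoxylated, electron-rich pair that gives a 2,2'-dialkoxy diaryl ether. Mechanistically, photoreduced Ni(0) adds to Ar–OTf, phenoxide displaces the triflate on Ni(II), and photocatalyst-mediated oxidation to Ni(III) triggers C–O reductive elimination. The closest known reaction is Ni/photoredox etherification of aryl halides with alcohols. No stereocentre is involved, and the mild, near-neutral conditions avoid epimerisation.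

**Step 6**
Reactants: 9
Product: 10 catechin-(3'-O-3''')-afzelechin (target)
Conditions: H2 (1 atm), Pd(OH)2/C, THF/MeOH, rt
Reagents that add atoms: none
Why: Hydrogenolysis removes all six benzyl ethers and both benzhydryl ethers at once, leaving the diaryl ether and the C-2/C-3 configurations unchanged.

## Compound list
1 | (+)-catechin | Oc1cc(O)c2c(c1)O[C@H](c1ccc(O)c(O)c1)[C@@H](O)C2 | starting material
2 | dichlorodiphenylmethane | ClC(Cl)(c1ccccc1)c1ccccc1 | starting material
3 | (+)-catechin 3',4'-O-diphenylmethylene ketal | Oc1cc(O)c2c(c1)O[C@H](c1ccc3OC(c4ccccc4)(c4ccccc4)Oc3c1)[C@@H](O)C2 | intermediate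
4 | benzyl bromide | BrCc1ccccc1 | starting material
5 | 3,5,7-tri-O-benzyl-3',4'-O-diphenylmethylene-(+)-catechin | C(c1ccccc1)Oc1cc(OCc2ccccc2)c2c(c1)O[C@H](c1ccc3OC(c4ccccc4)(c4ccccc4)Oc3c1)[C@@H](OCc1ccccc1)C2 | intermediate
6 | 3,5,7-tri-O-benzyl-4'-O-benzhydryl-(+)-catechin, 3'-OH free | C(c1ccccc1)Oc1cc(OCc2ccccc2)c2c(c1)O[C@H](c1ccc(OC(c3ccccc3)c3ccccc3)c(O)c1)[C@@H](OCc1ccccc1)C2 | intermediate
7 | trifluoromethanesulfonic anhydride | O=S(=O)(C(F)(F)F)OS(=O)(=O)C(F)(F)F | starting material
8 | aryl triflate of 6 | C(c1ccccc1)Oc1cc(OCc2ccccc2)c2c(c1)O[C@H](c1ccc(OC(c3ccccc3)c3ccccc3)c(OS(=O)(=O)C(F)(F)F)c1)[C@@H](OCc1ccccc1)C2 | intermediate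
9 | protected dimer | C(c1ccccc1)Oc1cc(OCc2ccccc2)c2c(c1)O[C@H](c1ccc(OC(c3ccccc3)c3ccccc3)c(Oc3cc([C@H]4Oc5cc(OCc6ccccc6)cc(OCc7ccccc7)c5C[C@@H]4OCc8ccccc8)ccc3OC(c9ccccc9)c%10ccccc%10)c1)[C@@H](OCc1ccccc1)C2 | intermediate
10 | catechin-(3'-O-3''')-afzelechin | Oc1cc(O)c2c(c1)O[C@H](c1ccc(O)c(Oc3cc([C@H]4Oc5cc(O)cc(O)c5C[C@@H]4O)ccc3O)c1)[C@@H](O)C2 | target

## Totals
- Total steps: 6.
- Longest linear sequence: 6 steps (1 → 3 → 5 → 6 → 8 → 9 → 10). Compound 6 is made once at double scale and split between Steps 4 and 5.

## Three steps most likely to fail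
1. **Step 5 (proposed new C–O coupling).** The bis-ortho-alkoxy, electron-rich, bulky partners may give low conversion, triflate hydrolysis, or A-ring quenching of the excited photocatalyst.
   - Fallback: convert 8 to the aryl pinacol boronate (Pd-catalysed Miyaura borylation of the triflate), then run a Cu(OAc)2 Chan–Lam coupling with 6. This is known chemistry and adds one step.
2. **Step 3 (regioselective ketal opening).** It may give the wrong regioisomer, or the Lewis acid may ionise the benzylic C-2–O bond.
   - Fallback: make 3,5,7-tri-O-benzylcatechin as in the fallback below, then silylate the more acidic 3'-OH (TBSCl, imidazole), benzylate the 4'-OH (BnBr, K2CO3), and remove the silyl group (TBAF). This gives the 4'-O-benzyl analogue of 6, which is carried through Steps 4–6 unchanged.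
3. **Step 1 (ketalisation of free catechin).** Ph2C+ could C-alkylate the nucleophilic phloroglucinol A ring.
   - Fallback: mask the B ring transiently as the phenylboronate (PhB(OH)2, toluene, Dean–Stark). Benzylate the A ring and 3-OH (BnBr, base), then release the catechol by transesterification with pinacol to give 3,5,7-tri-O-benzylcatechin. Form the Ph2C ketal on this A-ring-protected substrate (Ph2CCl2, K2CO3) to give 5 directly.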